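**Assumption:** gibberellic acid, the bulk fermentation plant-growth regulator, is taken as the cheap commercial starting material, so the route is a short partial synthesis from it. All carbon stereocentres except C16 are bought in.

**Retrosynthetic overview**
1. Target ⇐ its 1,2-didehydro derivative, by saturating the C1=C2 bond last.
2. 1,2-Didehydro target ⇐ 13-deoxygibberellic acid, by Markovnikov hydration of the 16-ene. This is the key C16–O bond, made on the exo face.
3. 13-Deoxygibberellic acid ⇐ 13-O-(methoxyoxalyl)gibberellic acid, by radical removal of the bridgehead C13 oxygen.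
4. That oxalate ⇐ gibberellic acid, by one-flask transient silylation and acylation.
5. No ring is formed: rings A, B, C, D and the 19,10-lactone come intact from gibberellic acid.

**Route**

Step 1
Reactants: 1 gibberellic acid
Product: 4 13-O-(methoxyoxalyl)gibberellic acid, via bis-TMS gibberellate 2 (not isolated), via bis-TMS 13-oxalate 3 (not isolated)
Conditions: TMSCl (2.3 equiv), pyridine, CH2Cl2, 0 °C; then ClC(O)CO2Me (2.5 equiv), DMAP (0.3 equiv), 0 °C to rt; then aq. citric acid, THF, 0 °C
Reagents that add atoms: methyl chlorooxalate, COC(=O)C(=O)Cl (the methoxyoxalyl group of 4); chlorotrimethylsilane, C[Si](C)(C)Cl (silyl groups of 2 and 3 only, gone in 4)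
Why: Transient silyl protection followed by DMAP-catalysed acylation: TMSCl/pyridine caps the acid and the secondary 3-OH but not the bridgehead tertiary 13-OH, the reactive acyl chloride then esterifies O13, and mild aqueous acid removes both TMS groups; no stereocentre is touched.

Step 2
Reactants: 4 13-O-(methoxyoxalyl)gibberellic acid
Product: 5 13-deoxygibberellic acid
Conditions: Bu3SnH (3 equiv), AIBN (0.2 equiv), toluene, 110 °C; dilute HCl, MeCN–hexane work-up
Reagents that add atoms: none
Why: Barton–McCombie-type radical deoxygenation of a tertiary methyl oxalate: the stannyl radical adds to the oxalate carbonyl, the C13–O bond breaks, and the bridgehead radical (orthogonal to the 16-ene, so no allylic chemistry) takes H from Sn–H with the configuration fixed by the cage.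

Step 3
Reactants: 5 13-deoxygibberellic acid
Product: 7 16-hydroxy-13-deoxy-16,17-dihydrogibberellic acid, via O-alkyl-N-arylhydroxylamine 6 (not isolated)
Conditions: Fe(acac)3 (0.3 equiv), PhSiH3 (3 equiv), 2,4,6-tri-tert-butylnitrosobenzene (2 equiv), EtOH–THF, Ar, 40 °C; then Zn, AcOH, 40 °C
Reagents that add atoms: 2,4,6-tri-tert-butylnitrosobenzene, CC(C)(C)c1cc(C(C)(C)C)c(N=O)c(C(C)(C)C)c1 (gives the C16 oxygen)
Why: Proposed new method: an iron hydride made from Fe(acac)3 and PhSiH3 transfers H to C17 of the 1,1-disubstituted alkene in preference to the slower-reacting 1,2-disubstituted C1=C2 bond (metal-hydride hydrogen atom transfer), and the tertiary C16 radical is caught at the oxygen of the nitroso group because the two ortho tert-butyl groups wall off nitrogen (the regiochemistry known from spin trapping of tertiary radicals); the anilino radical is reduced to hydroxylamine 6 and Zn/AcOH cuts its N–O bond, and the very large trap can reach only the convex exo face of the bicyclo[3.2.1]octane (syn to C14, away from the C11–C12 bridge that shields the endo face), which sets the exo C16–OH without O2, peroxides or cations (so no rearrangement and no lactonisation by the C7 acid); the closest known reaction types are the Mukaiyama hydration and the Fe(acac)3/PhSiH3 olefin hydroamination, in which unhindered nitrosoarenes trap the same radicals at nitrogen.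

Step 4
Reactants: 7 16-hydroxy-13-deoxy-16,17-dihydrogibberellic acid
Product: 8 the target gibberellin (16-hydroxy-13-deoxy-1,2,16,17-tetrahydrogibberellic acid)
Conditions: H2 (1 atm), 5% Rh/Al2O3, EtOAc–THF, rt
Reagents that add atoms: none
Why: Heterogeneous catalytic hydrogenation of the only remaining alkene, a strained cis-disubstituted C1=C2 bond; rhodium on alumina is chosen because it has little tendency to hydrogenolyse the allylic lactone C10–O bond, and no stereocentre is created (C1 and C2 become CH2).

**Compound list**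
1 | gibberellic acid: natural ent-gibberellane skeleton, 3β-OH, bridgehead 13-OH, 1-ene, 16-ene (exocyclic CH2), 19,10-lactone on the α face, 7-CO2H on C6 | C[C@@]12C(=O)O[C@]3(C=C[C@@H]1O)[C@@H]1CC[C@]4(O)C[C@]1(CC4=C)[C@@H](C(=O)O)[C@@H]32 | starting material
2 | trimethylsilyl 3-O-(trimethylsilyl)gibberellate (13-OH free; configuration as 1) | C[C@@]12C(=O)O[C@]3(C=C[C@@H]1O[Si](C)(C)C)[C@@H]1CC[C@]4(O)C[C@]1(CC4=C)[C@@H](C(=O)O[Si](C)(C)C)[C@@H]32 | intermediate
3 | trimethylsilyl 13-O-(methoxyoxalyl)-3-O-(trimethylsilyl)gibberellate (configuration as 1) | C[C@@]12C(=O)O[C@]3(C=C[C@@H]1O[Si](C)(C)C)[C@@H]1CC[C@]4(OC(=O)C(=O)OC)C[C@]1(CC4=C)[C@@H](C(=O)O[Si](C)(C)C)[C@@H]32 | intermediate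
4 | 13-O-(methoxyoxalyl)gibberellic acid (methyl oxalate on bridgehead O13; 3β-OH and 7-CO2H free) | C[C@@]12C(=O)O[C@]3(C=C[C@@H]1O)[C@@H]1CC[C@]4(OC(=O)C(=O)OC)C[C@]1(CC4=C)[C@@H](C(=O)O)[C@@H]32 | intermediate
5 | 13-deoxygibberellic acid (H on bridgehead C13, otherwise as 1) | C[C@@]12C(=O)O[C@]3(C=C[C@@H]1O)[C@@H]1CC[C@@H]4C[C@]1(CC4=C)[C@@H](C(=O)O)[C@@H]32 | intermediate
6 | O-(13-deoxy-16,17-dihydrogibberellic acid-16-yl)-N-(2,4,6-tri-tert-butylphenyl)hydroxylamine (C16–O exo, syn to the C14 bridge; 17-CH3 endo) | C[C@@]12C(=O)O[C@]3(C=C[C@@H]1O)[C@@H]1CC[C@@H]4C[C@]1(C[C@@]4(C)ONc5c(C(C)(C)C)cc(C(C)(C)C)cc5C(C)(C)C)[C@@H](C(=O)O)[C@@H]32 | intermediate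
7 | 16-hydroxy-13-deoxy-16,17-dihydrogibberellic acid (the 1,2-didehydro derivative of the target; 16-OH exo, 17-CH3 endo, 1-ene kept) | C[C@@]12C(=O)O[C@]3(C=C[C@@H]1O)[C@@H]1CC[C@@H]4C[C@]1(C[C@@]4(C)O)[C@@H](C(=O)O)[C@@H]32 | intermediate
8 | the target gibberellin, 16-hydroxy-13-deoxy-1,2,16,17-tetrahydrogibberellic acid (3β-OH, exo 16-OH with endo 17-CH3, 19,10-lactone, 7-CO2H, ring A saturated) | C[C@@]12C(=O)O[C@]3(CC[C@@H]1O)[C@@H]1CC[C@@H]4C[C@]1(C[C@@]4(C)O)[C@@H](C(=O)O)[C@@H]32 | target

**Totals**
Total step count: 4. Longest linear sequence: 4 steps (1 → 4 → 5 → 7 → 8).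

**Three steps most likely to fail**

Step 1 (the transient silylation may not fully spare the 13-OH, or the oxalate may suffer on work-up). The fallback sets out from 1 and comes back at 5, using a lasting protecting group instead of a transient one. Ac2O in pyridine acetylates only the secondary 3-OH and gives 3-O-acetylgibberellic acid F1. ClC(O)CO2Me with DMAP in pyridine then gives 3-O-acetyl-13-O-(methoxyoxalyl)gibberellic acid F2. Bu3SnH/AIBN in toluene at 110 °C gives 3-O-acetyl-13-deoxygibberellic acid F3. K2CO3/KHCO3-buffered MeOH at 0 °C (pH about 10, to avoid the base-induced lactone shift) removes the acetate and gives 5.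

Step 3 (the proposed new hydration; trapping by the hindered nitroso compound may be too slow, or the reagent may be reduced first). The fallback uses known chemistry, sets out from 5 and comes back at 7. A classical Mukaiyama hydration with Co(acac)2, PhSiH3 and O2 (1 atm) in THF at rt traps the same C16 radical with O2, mainly from the exo face. It gives 7 together with 16-hydroperoxy-13-deoxy-16,17-dihydrogibberellic acid F4, which PPh3 reduces to 7 in the same flask. The minor 16-epimer is removed by chromatography.

Step 4 (hydrogenolysis of the allylic lactone on the metal surface). The fallback sets out from 7 and comes back at 8. Diimide, made in the flask from KO2CN=NCO2K and AcOH in MeOH at rt, transfers H2 to the strained cis alkene in a concerted way with no metal surface, so the allylic C–O bond cannot be cleaved. No new compound is formed on the way.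

**Further compounds**
F1 | step 1 | 3-O-acetylgibberellic acid | C[C@@]12C(=O)O[C@]3(C=C[C@@H]1OC(C)=O)[C@@H]1CC[C@]4(O)C[C@]1(CC4=C)[C@@H](C(=O)O)[C@@H]32
F2 | step 1 | 3-O-acetyl-13-O-(methoxyoxalyl)gibberellic acid | C[C@@]12C(=O)O[C@]3(C=C[C@@H]1OC(C)=O)[C@@H]1CC[C@]4(OC(=O)C(=O)OC)C[C@]1(CC4=C)[C@@H](C(=O)O)[C@@H]32
F3 | step 1 | 3-O-acetyl-13-deoxygibberellic acid | C[C@@]12C(=O)O[C@]3(C=C[C@@H]1OC(C)=O)[C@@H]1CC[C@@H]4C[C@]1(CC4=C)[C@@H](C(=O)O)[C@@H]32
F4 | step 3 | 16-hydroperoxy-13-deoxy-16,17-dihydrogibberellic acid (exo OOH) | C[C@@]12C(=O)O[C@]3(C=C[C@@H]1O)[C@@H]1CC[C@@H]4C[C@]1(C[C@@]4(C)OO)[C@@H](C(=O)O)[C@@H]32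
F0 | step 4 | none | none
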